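If right-handed product stood in no table, I could still estimate it by difference, and this is what I would watch on a repeat. I carried one number, the loss ratio: right-handed substrate lost divided by left-handed substrate lost.

the same everywhere: left-handed substrate 10 mM; right-handed substrate 10 mM
- west: coupling partner 3 equiv; free catalyst 9 mol%; the very flask that is asked about, followed so far
- north-west: coupling partner 3 equiv; free catalyst 18 mol%; run made earlier
- flask: coupling partner 3.00 equiv; free catalyst 9 mol%; time 2.0 min

| run | time / s | left-handed substrate / % | right-handed substrate / % | left-handed product / % |
|---|---|---|---|---|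
| west | 10.0 | 47.0 | 44.9 | 2.4 |
| west | 12.0 | 47.0 | 44.8 | 2.5 |
| west | 20.0 | 46.3 | 44.4 | 3.3 |
| west | 30.0 | 46.3 | 43.6 | 3.9 |
| west | 50.0 | 45.5 | 43.4 | 4.3 |
| west | 60.0 | 45.7 | 42.9 | 4.4 |
| north-west | 10.0 | 44.3 | 40.9 | 4.7 |
| north-west | 15.0 | 43.4 | 40.2 | 6.2 |
| north-west | 25.0 | 42.5 | 38.9 | 7.2 |
| north-west | 40.0 | 42.1 | 37.9 | 7.5 |
| north-west | 50.0 | 41.8 | 38.2 | 8.0 |

(readings scatter by 0.3 percentage points)

- free catalyst is single-handed; left-handed substrate and right-handed substrate are mirror images of each other, charged as a racemate, each of them at the stated concentration
- the numbers in the tables scatter by 0.3 percentage points (one standard deviation)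
- an excess is the difference of the two amounts in percent of their sum
- an excess is below zero if the other one leads

- part of the left-handed substrate and right-handed substrate charged together that has reacted at 2.0 min
- excess of left-handed product over right-handed product in the product at 2.0 min
- excess of right-handed substrate over left-handed substrate among what is left of the two at 2.0 min

I followed the west run in slow motion. In the first 10.0 s, a burst took left-handed substrate to 47.0 %, right-handed substrate to 44.9 %, and left-handed product to 2.4 %. By 30.0 s left-handed product stood at 3.9 %, and the next reading added 0.4 percentage points. Between 50.0 s and 60.0 s it gained 0.1 points, inside the scatter of 0.3 points, though left-handed substrate still stood at 45.7 %. The north-west run, with twice the catalyst, reached twice that product. I therefore read the stop as a dying catalyst and took the last west readings as nearly final.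

Left-handed substrate lost, 4.30 %, matched left-handed product, 4.4 %. I chose to count right-handed loss as product too, as in a kinetic resolution:

r = (c charged − c right-handed substrate) / (c charged − c left-handed substrate) = 1.65

product excess = (1 − r) / (1 + r) = −24.6 %

The same readings gave me 11.4 % reacted and a substrate excess of −3.16 %.

The forecast differed on the product. It gave 11.8 % reacted (8.3 % to 12.6 %), a product excess of 5 % (−25 % to 12 %) and a substrate excess of −3.2 % (−3.9 % to −2.5 %). Of the early right-handed loss it said: “it looks like right-handed substrate held on the catalyst rather than product”.

The flask gave 12.3 % reacted, a product excess of −22.4 % and a substrate excess of −3.16 %.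

    free catalyst + left-handed substrate ⇌ catalyst intermediate A (K = 44.0 L mol⁻¹, k = 1300 L mol⁻¹ s⁻¹)
    free catalyst + right-handed substrate ⇌ catalyst intermediate B (K = 200 L mol⁻¹, k = 7600 L mol⁻¹ s⁻¹)
    coupling partner + catalyst intermediate A → free catalyst + left-handed product (k = 22.0 L mol⁻¹ s⁻¹)
    coupling partner + catalyst intermediate B → free catalyst + right-handed product (k = 7.90 L mol⁻¹ s⁻¹)
    free catalyst → spent catalyst (k = 0.180 s⁻¹)
    free catalyst ⇌ dormant form (K = 18.0, k = 0.110 s⁻¹)

At 2.00 min the flask held 4.75 % left-handed product and 7.49 % right-handed product, a ratio of 1.58 where I had carried 1.65. The reverse step of catalyst intermediate A to free catalyst and left-handed substrate may be called the main reason for that sign: the run without it gave a product excess of 79.3 % against −22.4 %. The neighbour with 15 mol% of free catalyst lost its substrates in a ratio of 1.54, which by the same reckoning gave −21.3 %, and its product excess stood at −21.0 %.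

The numbers in the tables are simulated on assumed constants.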